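**Retrosynthetic overview**

1. C7–C8 (last step): Stille coupling of the stannyl lactone 39 with the Z-vinyl iodide 29 (C8–C24).
2. C15–C16 and the C16 stereocentre: a dienylalanate (from carboalumination of enyne 24) adds to the oxiranyl ketone 15, then the dienyl group shifts from C17 to C16 (semipinacol 1,2-shift with inversion), unveiling the C17 ketone and the CH2OH group.
3. C18–C19: Ipc2B syn-aldol of the (R)-oxiranyl ethyl ketone 12 with aldehyde 9. C21–C22 and C11–C12: Negishi couplings of chiral-pool 3-bromo-2-methylpropyl units. C8=C9: Stork–Zhao olefination.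
4. Rings: the oxirane is bought (methyl (R)-glycidate) and consumed in the 1,2-shift; the only ring of the target, the δ-lactone, is closed by RCM in fragment 39 (Brown crotylation, acryloylation, RCM) before the final coupling.

Assumption: (–)-Ipc2BOTf (from (+)-α-pinene) sends a Z-enol borinate to the Si face of an aldehyde, the same sense as (–)-Ipc2B-crotyl reagents; positions are quoted in kazusamycin numbering (C1 lactone carbonyl to C24 acid).

**Route**

Step 1
Reactants: 1 methyl acetoacetate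
Product: 2 2-(trimethylsilyl)ethyl 3-oxobutanoate
Conditions: Me3SiCH2CH2OH (1.1 equiv), DMAP (0.2 equiv), toluene, 110 °C, 4 Å MS (removal of MeOH)
Reagents that add atoms: 2-(trimethylsilyl)ethanol, C[Si](C)(C)CCO
Why: DMAP-catalysed transesterification of a β-keto ester installs the fluoride-cleavable TMSE ester; no stereocentre is involved.

Step 2
Reactants: 2 2-(trimethylsilyl)ethyl 3-oxobutanoate
Product: 3 2-(trimethylsilyl)ethyl (2E)-3-(trifluoromethanesulfonyloxy)but-2-enoate
Conditions: Tf2O, 25% aq. Me4NOH, hexanes, 5 °C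
Reagents that add atoms: triflic anhydride, O=S(=O)(OS(=O)(=O)C(F)(F)F)C(F)(F)F
Why: Frantz stereoselective enol triflation: the non-chelated tetramethylammonium enolate is trapped as the (E)-triflate (OTf trans to the ester), which fixes the later 22E geometry.

Step 3
Reactants: 4 (R)-3-bromo-2-methylpropan-1-ol; 3 2-(trimethylsilyl)ethyl (2E)-3-(trifluoromethanesulfonyloxy)but-2-enoate
Product: 8 2-(trimethylsilyl)ethyl (2E,5S)-6-hydroxy-3,5-dimethylhex-2-enoate, via TMS ether 5 (not isolated), via alkylzinc bromide 6 (not isolated), via O-silylated coupling product 7 (not isolated)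
Conditions: HMDS, TMSCl (cat.), 23 °C, then vacuum; Zn dust, LiCl, THF, 50 °C; 3, Pd(OAc)2 (2 mol %), SPhos (4 mol %), THF, 23 °C; citric acid, MeOH
Reagents that add atoms: none
Why: Negishi sp3–sp2 cross-coupling: zinc insertion into the transiently O-silylated bromide and Pd/SPhos coupling with the enol triflate go with retention of alkene geometry, and the C20 stereocentre (chiral pool) is not touched.

Step 4
Reactants: 8 2-(trimethylsilyl)ethyl (2E,5S)-6-hydroxy-3,5-dimethylhex-2-enoate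
Product: 9 2-(trimethylsilyl)ethyl (2E,5S)-3,5-dimethyl-6-oxohex-2-enoate
Conditions: Dess–Martin periodinane, CH2Cl2, 0 → 23 °C; used crude
Reagents that add atoms: none
Why: Dess–Martin oxidation gives the α-methyl aldehyde under non-basic conditions, so C20 does not epimerise.

Step 5
Reactants: 10 methyl (2R)-oxirane-2-carboxylate (methyl (R)-glycidate)
Product: 11 (2R)-N-methoxy-N-methyloxirane-2-carboxamide
Conditions: MeNH(OMe)·HCl, i-PrMgCl, THF, –20 °C
Reagents that add atoms: N,O-dimethylhydroxylamine hydrochloride, CNOC.Cl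
Why: Weinreb amide formation from the ester by the i-PrMgCl protocol is fast at –20 °C, below the temperature at which the oxirane is opened.

Step 6
Reactants: 11 (2R)-N-methoxy-N-methyloxirane-2-carboxamide
Product: 12 1-[(2R)-oxiran-2-yl]propan-1-one
Conditions: EtMgBr, THF, –78 → –40 °C; aq. NH4Cl; handled as a solution (volatile)
Reagents that add atoms: ethylmagnesium bromide, CC[Mg]Br
Why: Weinreb ketone synthesis: the magnesium chelate stops at the ketone stage and the oxirane stereocentre (the future C16) is untouched.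

Step 7
Reactants: 12 1-[(2R)-oxiran-2-yl]propan-1-one; 9 2-(trimethylsilyl)ethyl (2E,5S)-3,5-dimethyl-6-oxohex-2-enoate
Product: 14 2-(trimethylsilyl)ethyl (2E,5S,6R,7S)-6-hydroxy-3,5,7-trimethyl-8-[(2R)-oxiran-2-yl]-8-oxooct-2-enoate, via Z-enol diisopinocampheylborinate 13 (not isolated)
Conditions: (–)-Ipc2BOTf, i-Pr2NEt, CH2Cl2, –78 °C, 3 h; 9, –78 → –20 °C, 16 h; pH 7 buffer, MeOH, 30% H2O2, 0 °C
Reagents that add atoms: none
Why: Paterson boron aldol: only the ethyl side enolises (the oxiranyl C–H cannot), the Z-enol borinate reacts through a chair Zimmerman–Traxler transition state to give the 18,19-syn adduct, and the Ipc ligands direct attack to the aldehyde Si face (18S,19R, all-syn with C20).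

Step 8
Reactants: 14 2-(trimethylsilyl)ethyl (2E,5S,6R,7S)-6-hydroxy-3,5,7-trimethyl-8-[(2R)-oxiran-2-yl]-8-oxooct-2-enoate
Product: 15 2-(trimethylsilyl)ethyl (2E,5S,6R,7S)-3,5,7-trimethyl-8-[(2R)-oxiran-2-yl]-8-oxo-6-(triethylsilyloxy)oct-2-enoate
Conditions: TESOTf, 2,6-lutidine, CH2Cl2, –78 °C (crude 14 used at once)
Reagents that add atoms: triethylsilyl triflate, CC[Si](CC)(CC)OS(=O)(=O)C(F)(F)F
Why: Silyl ether formation at –78 °C blocks the C19 hydroxyl, which could otherwise attack the oxirane.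

Step 9
Reactants: 16 (E)-1,2-dichloroethene; 17 ethynyltrimethylsilane
Product: 18 [(3E)-4-chlorobut-3-en-1-yn-1-yl]trimethylsilane
Conditions: 16 (5 equiv), Pd(PPh3)4 (2 mol %), CuI (5 mol %), n-BuNH2, Et2O, 23 °C
Reagents that add atoms: none
Why: Sonogashira coupling; excess dichloroethene secures mono-coupling with retention of the E geometry (future 12E).

Step 10
Reactants: 19 methyl (2S)-3-bromo-2-methylpropanoate; 18 [(3E)-4-chlorobut-3-en-1-yn-1-yl]trimethylsilane
Product: 21 methyl (2R,4E)-2-methyl-7-(trimethylsilyl)hept-4-en-6-ynoate, via alkylzinc bromide 20 (not isolated)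
Conditions: Zn dust, LiCl, THF, 40 °C; 18, Pd(OAc)2 (2 mol %), SPhos (4 mol %), THF, 50 °C
Reagents that add atoms: none
Why: Negishi coupling of the Roche-type zinc homoenolate with the activated alkenyl chloride goes with retention of the E geometry; the C10 stereocentre comes from the chiral pool.

Step 11
Reactants: 21 methyl (2R,4E)-2-methyl-7-(trimethylsilyl)hept-4-en-6-ynoate
Product: 22 (2R,4E)-2-methyl-7-(trimethylsilyl)hept-4-en-6-ynal
Conditions: DIBAL-H (1.05 equiv), CH2Cl2, –78 °C; MeOH, then aq. Rochelle salt; used crude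
Reagents that add atoms: none
Why: DIBAL-H half-reduction of the ester at –78 °C stops at the tetrahedral aluminium hemiacetal, which gives the aldehyde on work-up.

Step 12
Reactants: 22 (2R,4E)-2-methyl-7-(trimethylsilyl)hept-4-en-6-ynal
Product: 23 [(3E,6R,7Z)-8-iodo-6-methyldeca-3,7-dien-1-yn-1-yl]trimethylsilane
Conditions: n-PrPPh3Br, n-BuLi, THF, 23 °C; I2, –78 °C; NaHMDS, –20 °C; 22, –78 → –20 °C
Reagents that add atoms: propyltriphenylphosphonium bromide, CCC[P+](c1ccccc1)(c1ccccc1)c1ccccc1.[Br-]; iodine, II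
Why: Stork–Zhao olefination: the α-iodo ylide gives the (Z)-iodoalkene (iodine cis to C10) under kinetic control, which sets the 8Z geometry and the ethyl branch.

Step 13
Reactants: 23 [(3E,6R,7Z)-8-iodo-6-methyldeca-3,7-dien-1-yn-1-yl]trimethylsilane
Product: 24 (3Z,5R,7E)-3-iodo-5-methyldeca-3,7-dien-9-yne
Conditions: K2CO3 (cat.), MeOH, 23 °C
Reagents that add atoms: none
Why: Base-catalysed protodesilylation of the alkynylsilane; no stereocentre or alkene is affected.

Step 14
Reactants: 24 (3Z,5R,7E)-3-iodo-5-methyldeca-3,7-dien-9-yne; 15 2-(trimethylsilyl)ethyl (2E,5S,6R,7S)-3,5,7-trimethyl-8-[(2R)-oxiran-2-yl]-8-oxo-6-(triethylsilyloxy)oct-2-enoate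
Product: 28 2-(trimethylsilyl)ethyl (2E,5S,6R,7S,9S,10E,12E,15R,16Z)-9-(hydroxymethyl)-17-iodo-3,5,7,11,15-pentamethyl-8-oxo-6-(triethylsilyloxy)nonadeca-2,10,12,16-tetraenoate, via dienyl(dimethyl)alane 25 (not isolated), via lithium dienyl(trimethyl)aluminate 26 (not isolated), via tertiary aluminate alkoxide 27 (not isolated)
Conditions: AlMe3 (2 equiv), Cp2ZrCl2 (0.25 equiv), CH2Cl2, 0 → 23 °C; vacuum (removal of excess AlMe3); MeLi (1 equiv), THF, –78 °C; 15 (0.7 equiv), –78 → –40 °C; CH2Cl2, BF3·OEt2 (5 equiv), –78 °C; aq. NaHCO3/Rochelle salt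
Reagents that add atoms: trimethylaluminium, C[Al](C)C
Why: Proposed new method: Zr-catalysed syn-methylalumination (Negishi) gives the (E,E)-dienylalane, whose lithium alanate transfers the dienyl group to the ketone; BF3 then activates the oxirane and the electron-rich aluminate alkoxide pushes the dienyl group (best migrating group through π-participation) from C17 to C16 anti to the breaking C16–O bond, so the (R)-oxirane carbon becomes (16S) whatever the C17 configuration while the C17 ketone and the CH2OH are released, a semipinacol 1,2-shift that amounts to an invertive α-dienylation of an epoxy ketone; the closest known reactions are the Suzuki–Tsuchihashi/Maruoka–Yamamoto rearrangement of 2,3-epoxy alcohol silyl ethers with alkenyl migration and the organoaluminium-promoted pinacol-type shift of β-mesyloxy alcohols, neither of which has been run as an alanate addition/shift relay or with a dienyl group moving onto a terminal oxirane.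

Step 15
Reactants: 28 2-(trimethylsilyl)ethyl (2E,5S,6R,7S,9S,10E,12E,15R,16Z)-9-(hydroxymethyl)-17-iodo-3,5,7,11,15-pentamethyl-8-oxo-6-(triethylsilyloxy)nonadeca-2,10,12,16-tetraenoate
Product: 29 (2E,5S,6R,7S,9S,10E,12E,15R,16Z)-6-hydroxy-9-(hydroxymethyl)-17-iodo-3,5,7,11,15-pentamethyl-8-oxononadeca-2,10,12,16-tetraenoic acid
Conditions: TASF (6 equiv), DMF–H2O (20:1), 0 → 23 °C; aq. NH4Cl
Reagents that add atoms: none
Why: Fluoride-mediated deprotection: TASF removes the TES ether and fragments the TMSE ester (β-silyl elimination to ethene) under near-neutral conditions that β-hydroxy ketones tolerate, and it is done before the base-labile lactone is attached.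

Step 16
Reactants: 30 prop-2-yn-1-ol
Product: 31 (2E)-3-(tributylstannyl)prop-2-en-1-ol
Conditions: Bu3SnH, AIBN (cat.), 80 °C; chromatography
Reagents that add atoms: tributyltin hydride, CCCC[SnH](CCCC)CCCC
Why: Radical hydrostannation of the terminal alkyne; reversible stannyl radical addition gives mainly the thermodynamic (E)-β-stannyl alkene (future 6E).

Step 17
Reactants: 31 (2E)-3-(tributylstannyl)prop-2-en-1-ol
Product: 32 (2E)-3-(tributylstannyl)prop-2-enal
Conditions: MnO2, CH2Cl2, 23 °C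
Reagents that add atoms: none
Why: MnO2 oxidation of the allylic alcohol gives the enal without touching the vinylstannane.

Step 18
Reactants: 32 (2E)-3-(tributylstannyl)prop-2-enal; 33 cis-but-2-ene
Product: 36 (1E,3R,4S)-4-methyl-1-(tributylstannyl)hexa-1,5-dien-3-ol, via crotylpotassium 34 (not isolated), via crotyldiisopinocampheylborane 35 (not isolated)
Conditions: 33, KOt-Bu, n-BuLi, THF, –78 → –45 °C; (+)-Ipc2BOMe, –78 °C; BF3·OEt2; 32, –78 °C; NaOH, H2O2, 0 °C
Reagents that add atoms: none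
Why: Brown (Z)-crotylboration: the chair transition state gives the syn adduct and the (+)-Ipc ligands (from (–)-α-pinene) direct attack to the aldehyde Re face, which sets C4 and C5 (both S in the lactone).

Step 19
Reactants: 36 (1E,3R,4S)-4-methyl-1-(tributylstannyl)hexa-1,5-dien-3-ol; 37 acryloyl chloride
Product: 38 (1E,3R,4S)-4-methyl-1-(tributylstannyl)hexa-1,5-dien-3-yl prop-2-enoate
Conditions: i-Pr2NEt, DMAP (cat.), CH2Cl2, –20 → 0 °C
Reagents that add atoms: none
Why: Acylation of the secondary allylic alcohol with retention at the carbinol carbon.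

Step 20
Reactants: 38 (1E,3R,4S)-4-methyl-1-(tributylstannyl)hexa-1,5-dien-3-yl prop-2-enoate
Product: 39 (5S,6R)-5-methyl-6-[(E)-2-(tributylstannyl)ethenyl]-5,6-dihydro-2H-pyran-2-one
Conditions: Grubbs II (5 mol %), CH2Cl2 (5 mM), 40 °C
Reagents that add atoms: none
Why: Ring-closing metathesis between the acrylate and the terminal vinyl group closes the cis-5,6-disubstituted α,β-unsaturated δ-lactone with loss of ethene; the internal stannyl alkene does not take part.

Step 21
Reactants: 29 (2E,5S,6R,7S,9S,10E,12E,15R,16Z)-6-hydroxy-9-(hydroxymethyl)-17-iodo-3,5,7,11,15-pentamethyl-8-oxononadeca-2,10,12,16-tetraenoic acid; 39 (5S,6R)-5-methyl-6-[(E)-2-(tributylstannyl)ethenyl]-5,6-dihydro-2H-pyran-2-one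
Product: 40 kazusamycin A
Conditions: Pd2(dba)3 (5 mol %), AsPh3 (20 mol %), CuI (10 mol %), NMP, 23 °C, dark
Reagents that add atoms: none
Why: Stille coupling (Farina conditions) joins C7 and C8 with retention of both alkene geometries (6E,8Z) under neutral conditions compatible with the lactone, the β-hydroxy ketone and the free acid.

**Compound list**

1 | methyl acetoacetate | COC(=O)CC(C)=O | starting material
2 | 2-(trimethylsilyl)ethyl 3-oxobutanoate | CC(=O)CC(=O)OCC[Si](C)(C)C | intermediate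
3 | 2-(trimethylsilyl)ethyl (2E)-3-(trifluoromethanesulfonyloxy)but-2-enoate | C/C(OS(=O)(=O)C(F)(F)F)=C\C(=O)OCC[Si](C)(C)C | intermediate
4 | (R)-3-bromo-2-methylpropan-1-ol | OC[C@@H](C)CBr | starting material
5 | [(2R)-3-bromo-2-methylpropoxy]trimethylsilane (not isolated) | C[Si](C)(C)OC[C@@H](C)CBr | intermediate
6 | bromo[(2R)-2-methyl-3-(trimethylsilyloxy)propyl]zinc (not isolated) | C[Si](C)(C)OC[C@@H](C)C[Zn]Br | intermediate
7 | 2-(trimethylsilyl)ethyl (2E,5S)-3,5-dimethyl-6-(trimethylsilyloxy)hex-2-enoate (not isolated) | C[Si](C)(C)OC[C@@H](C)C/C(C)=C/C(=O)OCC[Si](C)(C)C | intermediate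
8 | 2-(trimethylsilyl)ethyl (2E,5S)-6-hydroxy-3,5-dimethylhex-2-enoate | OC[C@@H](C)C/C(C)=C/C(=O)OCC[Si](C)(C)C | intermediate
9 | 2-(trimethylsilyl)ethyl (2E,5S)-3,5-dimethyl-6-oxohex-2-enoate | O=C[C@@H](C)C/C(C)=C/C(=O)OCC[Si](C)(C)C | intermediate
10 | methyl (2R)-oxirane-2-carboxylate | COC(=O)[C@H]1CO1 | starting material
11 | (2R)-N-methoxy-N-methyloxirane-2-carboxamide | CON(C)C(=O)[C@H]1CO1 | intermediate
12 | 1-[(2R)-oxiran-2-yl]propan-1-one | CCC(=O)[C@H]1CO1 | intermediate
13 | (Z)-enol bis[(–)-isopinocampheyl]borinate of 12 (not isolated) | C/C=C(\OB([C@@H]1C[C@@H]2C[C@H]([C@H]1C)C2(C)C)[C@@H]1C[C@@H]2C[C@H]([C@H]1C)C2(C)C)[C@H]1CO1 | intermediate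
14 | 2-(trimethylsilyl)ethyl (2E,5S,6R,7S)-6-hydroxy-3,5,7-trimethyl-8-[(2R)-oxiran-2-yl]-8-oxooct-2-enoate | O=C([C@H]1CO1)[C@@H](C)[C@H](O)[C@@H](C)C/C(C)=C/C(=O)OCC[Si](C)(C)C | intermediate
15 | 2-(trimethylsilyl)ethyl (2E,5S,6R,7S)-3,5,7-trimethyl-8-[(2R)-oxiran-2-yl]-8-oxo-6-(triethylsilyloxy)oct-2-enoate | O=C([C@H]1CO1)[C@@H](C)[C@H](O[Si](CC)(CC)CC)[C@@H](C)C/C(C)=C/C(=O)OCC[Si](C)(C)C | intermediate
16 | (E)-1,2-dichloroethene | Cl/C=C/Cl | starting material
17 | ethynyltrimethylsilane | C#C[Si](C)(C)C | starting material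
18 | [(3E)-4-chlorobut-3-en-1-yn-1-yl]trimethylsilane | Cl/C=C/C#C[Si](C)(C)C | intermediate
19 | methyl (2S)-3-bromo-2-methylpropanoate | COC(=O)[C@H](C)CBr | starting material
20 | bromo[(2S)-3-methoxy-2-methyl-3-oxopropyl]zinc (not isolated) | COC(=O)[C@H](C)C[Zn]Br | intermediate
21 | methyl (2R,4E)-2-methyl-7-(trimethylsilyl)hept-4-en-6-ynoate | COC(=O)[C@H](C)C/C=C/C#C[Si](C)(C)C | intermediate
22 | (2R,4E)-2-methyl-7-(trimethylsilyl)hept-4-en-6-ynal | O=C[C@H](C)C/C=C/C#C[Si](C)(C)C | intermediate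
23 | [(3E,6R,7Z)-8-iodo-6-methyldeca-3,7-dien-1-yn-1-yl]trimethylsilane | CCC(=C/[C@H](C)C/C=C/C#C[Si](C)(C)C)/I | intermediate
24 | (3Z,5R,7E)-3-iodo-5-methyldeca-3,7-dien-9-yne | CCC(=C/[C@H](C)C/C=C/C#C)/I | intermediate
25 | dimethyl[(1E,3E,6R,7Z)-8-iodo-2,6-dimethyldeca-1,3,7-trien-1-yl]alane (not isolated) | CCC(=C/[C@H](C)C/C=C/C(C)=C/[Al](C)C)/I | intermediate
26 | lithium trimethyl[(1E,3E,6R,7Z)-8-iodo-2,6-dimethyldeca-1,3,7-trien-1-yl]aluminate (not isolated) | [Li+].CCC(=C/[C@H](C)C/C=C/C(C)=C/[Al-](C)(C)C)/I | intermediate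
27 | lithium trimethylaluminate of the tertiary alkoxide formed from 26 and 15, dienyl and oxiranyl on C17, both C17 epimers (not isolated) | [Li+].CCC(=C/[C@H](C)C/C=C/C(C)=C/C(O[Al-](C)(C)C)([C@H]1CO1)[C@@H](C)[C@H](O[Si](CC)(CC)CC)[C@@H](C)C/C(C)=C/C(=O)OCC[Si](C)(C)C)/I | intermediate
28 | 2-(trimethylsilyl)ethyl (2E,5S,6R,7S,9S,10E,12E,15R,16Z)-9-(hydroxymethyl)-17-iodo-3,5,7,11,15-pentamethyl-8-oxo-6-(triethylsilyloxy)nonadeca-2,10,12,16-tetraenoate | CCC(=C/[C@H](C)C/C=C/C(C)=C/[C@@H](CO)C(=O)[C@@H](C)[C@H](O[Si](CC)(CC)CC)[C@@H](C)C/C(C)=C/C(=O)OCC[Si](C)(C)C)/I | intermediate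
29 | (2E,5S,6R,7S,9S,10E,12E,15R,16Z)-6-hydroxy-9-(hydroxymethyl)-17-iodo-3,5,7,11,15-pentamethyl-8-oxononadeca-2,10,12,16-tetraenoic acid | CCC(=C/[C@H](C)C/C=C/C(C)=C/[C@@H](CO)C(=O)[C@@H](C)[C@H](O)[C@@H](C)C/C(C)=C/C(=O)O)/I | intermediate
30 | prop-2-yn-1-ol | C#CCO | starting material
31 | (2E)-3-(tributylstannyl)prop-2-en-1-ol | CCCC[Sn](CCCC)(CCCC)/C=C/CO | intermediate
32 | (2E)-3-(tributylstannyl)prop-2-enal | CCCC[Sn](CCCC)(CCCC)/C=C/C=O | intermediate
33 | cis-but-2-ene | C/C=C\C | starting material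
34 | (Z)-but-2-en-1-ylpotassium (not isolated) | C/C=C\[CH2-].[K+] | intermediate
35 | (Z)-but-2-en-1-ylbis[(+)-isopinocampheyl]borane (not isolated) | C/C=C\CB([C@H]1C[C@H]2C[C@@H]([C@@H]1C)C2(C)C)[C@H]1C[C@H]2C[C@@H]([C@@H]1C)C2(C)C | intermediate
36 | (1E,3R,4S)-4-methyl-1-(tributylstannyl)hexa-1,5-dien-3-ol | CCCC[Sn](CCCC)(CCCC)/C=C/[C@H](O)[C@@H](C)C=C | intermediate
37 | acryloyl chloride | C=CC(Cl)=O | starting material
38 | (1E,3R,4S)-4-methyl-1-(tributylstannyl)hexa-1,5-dien-3-yl prop-2-enoate | CCCC[Sn](CCCC)(CCCC)/C=C/[C@H](OC(=O)C=C)[C@@H](C)C=C | intermediate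
39 | (5S,6R)-5-methyl-6-[(E)-2-(tributylstannyl)ethenyl]-5,6-dihydro-2H-pyran-2-one | CCCC[Sn](CCCC)(CCCC)/C=C/[C@@H]1OC(=O)C=C[C@@H]1C | intermediate
40 | kazusamycin A, (2E,5S,6R,7S,9S,10E,12E,15R,16Z,18E)-17-ethyl-6-hydroxy-9-(hydroxymethyl)-3,5,7,11,15-pentamethyl-19-[(2S,3S)-3-methyl-6-oxo-3,6-dihydro-2H-pyran-2-yl]-8-oxononadeca-2,10,12,16,18-pentaenoic acid | CCC(=C/[C@H](C)C/C=C/C(C)=C/[C@@H](CO)C(=O)[C@@H](C)[C@H](O)[C@@H](C)C/C(C)=C/C(=O)O)/C=C/[C@@H]1OC(=O)C=C[C@@H]1C | target

**Step count and risks**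

Total step count: 21. Longest linear sequence: 9 steps (1 → 2 → 3 → 4 → 7 → 8 → 14 → 15 → 21).

Step 14 (the proposed new step) is the most likely to fail. Residual AlMe3 can transfer methyl instead of the dienyl group, the dienylic C17–O bond can ionise, and fluoride can open the oxirane. The fallback uses known chemistry, sets out from 24 and 15, and comes back at 28. Enyne 24 is carboaluminated and converted to the alanate as before, the alanate is added to 15 at –78 °C, and the reaction is quenched with Rochelle salt so that the tertiary epoxy alcohol F1 is isolated and purified (alkenylalanate carbonyl addition). TMS-imidazole then gives the trimethylsilyl ether F2, which undergoes the established epoxy silyl ether semipinacol rearrangement (BF3·OEt2 or TiCl4, CH2Cl2, –78 °C; alkenyl migration with inversion) to give 28. The approach changes from a metal-alkoxide relay in one flask to a discrete silyl-ether rearrangement of an isolated substrate.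

Step 7 is the second risk. A boron aldol of an oxiranyl ketone is untested, three stereo-elements compete (the Z-enolate must add in the Felkin sense against its usual preference), and the β-hydroxy epoxy ketone 14 can cyclise. The fallback inverts the order of events, sets out from 12 and 24, and comes back at 29. The addition/1,2-shift is run on the simple ketone 12 (cheap, used in excess) to give the ethyl ketone F3. Its primary alcohol is silylated (TESCl, imidazole) to give the silyl ether F4. A Paterson-type syn-aldol of F4 with aldehyde 9 (enolisation on the ethyl side; (–)-Ipc2BOTf/i-Pr2NEt or Sn(OTf)2/Et3N) gives the C19 alcohol F5, and TASF then removes the TES and TMSE groups to give 29.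

Step 21 is the third risk. The Z-trisubstituted iodide is hindered, the substrate carries a free acid and an epimerisable β-hydroxy ketone, and Pd(0) could ionise the allylic lactone. The fallback replaces tin by boron and builds the lactone partner differently; it sets out from 35 and 29 and comes back at 40. Acrolein is crotylated with 35 to give the dienol F6, which is acryloylated as in step 19 to the acrylate F7. A tandem ring-closing/cross-metathesis with vinylboronic acid pinacol ester (Hoveyda–Grubbs II, CH2Cl2, 40 °C) gives the boronate lactone F8. Suzuki–Miyaura coupling of F8 with 29 (Pd(PPh3)4, TlOEt, THF–H2O, 23 °C) gives 40.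

Further compounds
F1 | step 14 | 2-(trimethylsilyl)ethyl (2E,5S,6R,7S,9E,11E,14R,15Z)-8-hydroxy-16-iodo-3,5,7,10,14-pentamethyl-8-[(2R)-oxiran-2-yl]-6-(triethylsilyloxy)octadeca-2,9,11,15-tetraenoate (both C8 epimers) | CCC(=C/[C@H](C)C/C=C/C(C)=C/C(O)([C@H]1CO1)[C@@H](C)[C@H](O[Si](CC)(CC)CC)[C@@H](C)C/C(C)=C/C(=O)OCC[Si](C)(C)C)/I
F2 | step 14 | trimethylsilyl ether of F1 at the tertiary hydroxyl | CCC(=C/[C@H](C)C/C=C/C(C)=C/C(O[Si](C)(C)C)([C@H]1CO1)[C@@H](C)[C@H](O[Si](CC)(CC)CC)[C@@H](C)C/C(C)=C/C(=O)OCC[Si](C)(C)C)/I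
F3 | step 7 | (4S,5E,7E,10R,11Z)-4-(hydroxymethyl)-12-iodo-6,10-dimethyltetradeca-5,7,11-trien-3-one | CCC(=C/[C@H](C)C/C=C/C(C)=C/[C@@H](CO)C(=O)CC)/I
F4 | step 7 | (4S,5E,7E,10R,11Z)-12-iodo-6,10-dimethyl-4-[(triethylsilyloxy)methyl]tetradeca-5,7,11-trien-3-one | CCC(=C/[C@H](C)C/C=C/C(C)=C/[C@@H](CO[Si](CC)(CC)CC)C(=O)CC)/I
F5 | step 7 | 2-(trimethylsilyl)ethyl (2E,5S,6R,7S,9S,10E,12E,15R,16Z)-6-hydroxy-17-iodo-3,5,7,11,15-pentamethyl-8-oxo-9-[(triethylsilyloxy)methyl]nonadeca-2,10,12,16-tetraenoate | CCC(=C/[C@H](C)C/C=C/C(C)=C/[C@@H](CO[Si](CC)(CC)CC)C(=O)[C@@H](C)[C@H](O)[C@@H](C)C/C(C)=C/C(=O)OCC[Si](C)(C)C)/I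
F6 | step 21 | (3S,4S)-4-methylhexa-1,5-dien-3-ol | C=C[C@H](O)[C@@H](C)C=C
F7 | step 21 | (3S,4S)-4-methylhexa-1,5-dien-3-yl prop-2-enoate | C=C[C@H](OC(=O)C=C)[C@@H](C)C=C
F8 | step 21 | (5S,6S)-5-methyl-6-[(E)-2-(4,4,5,5-tetramethyl-1,3,2-dioxaborolan-2-yl)ethenyl]-5,6-dihydro-2H-pyran-2-one | CC1(C)OB(/C=C/[C@@H]2OC(=O)C=C[C@@H]2C)OC1(C)C
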